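**Plan**

- Retrosynthesis: the four MOM ethers come off last. Ring C is then cut in one stroke at O1–C8a and C4–C4a, leaving a ring A aryne and an (S)-3-aryl-3-silyloxypropanoate. The aryne precursor is cut at the aryl–CH2 bond into an iodo(silyl)aryl carbamate and (S)-lavandulyl iodide.
- Forward: phloroglucinol is dressed by two carbamate-directed ortho-lithiations (SiMe3, then I) and a Negishi coupling joins the lavandulyl chain. Carbamate-to-triflate exchange gives the silyl triflate, and ring C then arises in a single aryne O-arylation/acylation cascade with the silylated beta-hydroxy ester.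
- Enabling feature: O1 and the C4 carbonyl carbon sit on neighbouring carbons C8a and C4a of ring A, the retron of an aryne 1,2-difunctionalisation. The C5 oxygen next to C4a polarises the C4a–C8a aryne so that the alkoxide enters at C8a and the carbanion at C4a lies six atoms from the ester carbon.
- Stereochemistry: C2 (S) comes from a RuCl(p-cymene)[(S,S)-TsDPEN] transfer hydrogenation of a beta-keto ester and is carried through untouched. The lavandulyl centre ((R) in the target) comes from an Evans deconjugative alkylation on (S)-4-benzyloxazolidin-2-one.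

Key step: step 16

Assumption: 1-(2,4-dihydroxy-5-methoxyphenyl)ethan-1-one is taken as a commercial catalogue compound.
Remark: "lavandulyl" stands for 5-methyl-2-(prop-1-en-2-yl)hex-4-en-1-yl. Its descriptor is (S) in the alcohol, iodide and zinc reagent and (R) once the CH2 carries the arene; only the CIP priorities change, not the spatial arrangement.

**Route**

Step 1
Reactants: 1 (S)-4-benzyloxazolidin-2-one; 2 3-methylbut-2-enoyl chloride
Product: 4 (S)-4-benzyl-3-(3-methylbut-2-enoyl)oxazolidin-2-one, via N-lithio oxazolidinone 3 (not isolated)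
Conditions: n-BuLi, THF, −78 °C; then 2, −78 → 0 °C
Reagents that add atoms: none
Why: N-acylation of the lithiated oxazolidinone by the acid chloride (standard loading of an Evans auxiliary); deprotonating first avoids ketene formation and deconjugation of the enoyl chloride.

Step 2
Reactants: 4 (S)-4-benzyl-3-(3-methylbut-2-enoyl)oxazolidin-2-one; 5 prenyl bromide (1-bromo-3-methylbut-2-ene)
Product: 7 (S)-4-benzyl-3-[(2S)-5-methyl-2-(prop-1-en-2-yl)hex-4-enoyl]oxazolidin-2-one, via sodium (Z)-dienolate 6 (not isolated)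
Conditions: NaN(SiMe3)2, THF, −78 °C; then 5, −78 → −40 °C; AcOH quench at −78 °C
Reagents that add atoms: none
Why: Evans asymmetric alkylation in its deconjugative form: gamma-deprotonation of the s-cis enoyl imide gives the chelated (Z)-dienolate, which should be alkylated at the alpha carbon on the face opposite the benzyl group, setting the lavandulyl centre ((2S) here, the arrangement that becomes (R) in the target).

Step 3
Reactants: 7 (S)-4-benzyl-3-[(2S)-5-methyl-2-(prop-1-en-2-yl)hex-4-enoyl]oxazolidin-2-one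
Product: 8 (S)-lavandulol
Conditions: LiBH4, H2O (1 equiv), Et2O, 0 °C
Reagents that add atoms: none
Why: reductive cleavage of the N-acyloxazolidinone to the primary alcohol; the alkenes and the alpha stereocentre should be untouched and the auxiliary is recovered.

Step 4
Reactants: 8 (S)-lavandulol
Product: 9 (S)-lavandulyl iodide
Conditions: I2, PPh3, imidazole, CH2Cl2, 0 °C → rt
Reagents that add atoms: iodine, II
Why: Appel-type iodination by SN2 displacement of the oxyphosphonium at the primary carbon, so the adjacent stereocentre is not involved.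

Step 5
Reactants: 10 phloroglucinol
Product: 11 3,5-bis(methoxymethoxy)phenol
Conditions: MOMCl (2 equiv), i-Pr2NEt, DMF, 0 °C → rt; chromatographic separation from mono- and tris-ethers
Reagents that add atoms: chloromethyl methyl ether (MOMCl), COCCl
Why: Williamson-type O-alkylation run statistically; the threefold symmetry of phloroglucinol means only the degree of alkylation has to be controlled, and the free hydroxyl marks the oxygen that will become the triflate.

Step 6
Reactants: 11 3,5-bis(methoxymethoxy)phenol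
Product: 12 3,5-bis(methoxymethoxy)phenyl N,N-diethylcarbamate
Conditions: Et2NCOCl, K2CO3, MeCN, reflux
Reagents that add atoms: N,N-diethylcarbamoyl chloride, CCN(CC)C(Cl)=O
Why: O-carbamoylation of the phenol installs the strongest ortho-directing group of the ring on the oxygen that is later exchanged for triflate.

Step 7
Reactants: 12 3,5-bis(methoxymethoxy)phenyl N,N-diethylcarbamate
Product: 14 3,5-bis(methoxymethoxy)-2-(trimethylsilyl)phenyl N,N-diethylcarbamate, via aryllithium 13 (not isolated)
Conditions: s-BuLi, TMEDA, THF, −78 °C; then TMSCl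
Reagents that add atoms: chlorotrimethylsilane (TMSCl), C[Si](C)(C)Cl
Why: directed ortho-metalation at the position flanked by carbamate and OMOM (the carbamate outranks OMOM, so the site between the two OMOM groups should stay untouched), with the temperature kept at −78 °C to prevent the anionic ortho-Fries rearrangement.

Step 8
Reactants: 14 3,5-bis(methoxymethoxy)-2-(trimethylsilyl)phenyl N,N-diethylcarbamate
Product: 16 2-iodo-3,5-bis(methoxymethoxy)-6-(trimethylsilyl)phenyl N,N-diethylcarbamate, via aryllithium 15 (not isolated)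
Conditions: s-BuLi, TMEDA, THF, −78 °C; then I2
Reagents that add atoms: iodine, II
Why: second directed ortho-metalation at the remaining carbamate-flanked position (the silyl group blocks the first one), followed by iodine quench.

Step 9
Reactants: 9 (S)-lavandulyl iodide; 16 2-iodo-3,5-bis(methoxymethoxy)-6-(trimethylsilyl)phenyl N,N-diethylcarbamate
Product: 18 3,5-bis(methoxymethoxy)-2-[(2R)-lavandulyl]-6-(trimethylsilyl)phenyl N,N-diethylcarbamate, via alkylzinc iodide 17 (not isolated)
Conditions: Zn dust, LiCl, THF, 40 °C; then 16, Pd(OAc)2 (3 mol %), SPhos, THF, 25 → 50 °C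
Reagents that add atoms: none
Why: Negishi coupling: LiCl-assisted zinc insertion into the primary C–I bond, then coupling with the doubly ortho-substituted aryl iodide under a bulky biaryl(dialkyl)phosphine palladium catalyst; the stereocentre is beta to zinc and is not touched.

Step 10
Reactants: 18 3,5-bis(methoxymethoxy)-2-[(2R)-lavandulyl]-6-(trimethylsilyl)phenyl N,N-diethylcarbamate
Product: 19 3,5-bis(methoxymethoxy)-2-[(2R)-lavandulyl]-6-(trimethylsilyl)phenol
Conditions: LiAlH4, THF, 0 → 65 °C; Rochelle-salt work-up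
Reagents that add atoms: none
Why: reductive cleavage of the aryl O-carbamate by hydride attack at the carbamoyl carbon; aryl–SiMe3, MOM ethers and isolated alkenes are inert to LiAlH4.

Step 11
Reactants: 19 3,5-bis(methoxymethoxy)-2-[(2R)-lavandulyl]-6-(trimethylsilyl)phenol
Product: 20 3,5-bis(methoxymethoxy)-2-[(2R)-lavandulyl]-6-(trimethylsilyl)phenyl trifluoromethanesulfonate
Conditions: Tf2O, pyridine, CH2Cl2, −78 → 0 °C
Reagents that add atoms: trifluoromethanesulfonic anhydride (Tf2O), O=S(=O)(OS(=O)(=O)C(F)(F)F)C(F)(F)F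
Why: O-triflation of the ortho-silyl phenol gives the 2-(trimethylsilyl)aryl triflate, the standard fluoride-triggered aryne precursor.

Step 12
Reactants: 21 1-(2,4-dihydroxy-5-methoxyphenyl)ethan-1-one
Product: 22 1-[5-methoxy-2,4-bis(methoxymethoxy)phenyl]ethan-1-one
Conditions: MOMCl (3 equiv), K2CO3, acetone, reflux
Reagents that add atoms: chloromethyl methyl ether (MOMCl), COCCl
Why: Williamson-type O-alkylation of both phenols; carbonate in refluxing acetone should also alkylate the hydrogen-bonded 2-hydroxyl.

Step 13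
Reactants: 22 1-[5-methoxy-2,4-bis(methoxymethoxy)phenyl]ethan-1-one
Product: 23 methyl 3-[5-methoxy-2,4-bis(methoxymethoxy)phenyl]-3-oxopropanoate
Conditions: NaH, (MeO)2CO, THF, reflux; then cold 0.5 M HCl
Reagents that add atoms: dimethyl carbonate, COC(=O)OC
Why: crossed Claisen condensation of the methyl ketone enolate with dimethyl carbonate, driven by deprotonation of the beta-keto ester formed.

Step 14
Reactants: 23 methyl 3-[5-methoxy-2,4-bis(methoxymethoxy)phenyl]-3-oxopropanoate
Product: 24 methyl (3S)-3-hydroxy-3-[5-methoxy-2,4-bis(methoxymethoxy)phenyl]propanoate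
Conditions: RuCl(p-cymene)[(S,S)-TsDPEN] (1 mol %), HCO2H/Et3N (5:2), DMF, 40 °C
Reagents that add atoms: none
Why: Noyori asymmetric transfer hydrogenation of an aryl ketone; the (S,S) catalyst should deliver hydride to the face that gives the (S)-carbinol, in the same sense as acetophenone to (S)-1-phenylethanol, and this carbon becomes C2.

Step 15
Reactants: 24 methyl (3S)-3-hydroxy-3-[5-methoxy-2,4-bis(methoxymethoxy)phenyl]propanoate
Product: 25 methyl (3S)-3-[5-methoxy-2,4-bis(methoxymethoxy)phenyl]-3-(trimethylsilyloxy)propanoate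
Conditions: TMSCl, imidazole, CH2Cl2, 0 °C; filtered and used directly
Reagents that add atoms: chlorotrimethylsilane (TMSCl), C[Si](C)(C)Cl
Why: silylation of the secondary alcohol removes the O–H so that the alkoxide can later be released by fluoride under aprotic conditions.

Step 16
Reactants: 20 3,5-bis(methoxymethoxy)-2-[(2R)-lavandulyl]-6-(trimethylsilyl)phenyl trifluoromethanesulfonate; 25 methyl (3S)-3-[5-methoxy-2,4-bis(methoxymethoxy)phenyl]-3-(trimethylsilyloxy)propanoate
Product: 29 (2S)-2-[5-methoxy-2,4-bis(methoxymethoxy)phenyl]-5,7-bis(methoxymethoxy)-8-[(2R)-lavandulyl]chroman-4-one, via cesium alkoxide 26 (not isolated), via aryne 27 (not isolated), via aryl cesium adduct 28 (not isolated)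
Conditions: CsF (1.2 equiv), 18-crown-6, THF, 0 °C → rt; 25 (1.3 equiv); slow addition of 20
Reagents that add atoms: none
Why: Proposed new method: fluoride desilylates 25 to the naked alkoxide 26 and triggers 1,2-elimination of 20 to aryne 27; 26 adds through oxygen at C8a, and the resulting C4a aryl anion 28 attacks the methyl ester and expels methoxide, so O1–C8a and C4–C4a form in one operation. The closest known reaction types are the xanthone synthesis from arynes and methyl salicylates and the dihydroquinolinone synthesis from arynes and beta-amino esters (aryne insertion into an X–H bond followed by intramolecular acyl substitution). Ring C closes by 6-exo-trig attack of the aryl anion on the ester carbonyl. No stereocentre is formed: C2 is carried in from 25 with no bond to it broken, and the lavandulyl centre is remote. The step needs O-attack at C8a and not at C4a; the C5 methoxymethoxy group should secure this by polarising the aryne so that the nucleophile enters meta to it and the carbanion develops ortho to it, against the steric bias of the C8 side chain. The silyl ether keeps the medium free of O–H so that the aryl anion acylates instead of being protonated, and the excess of 25 should trap the liberated methoxide as MeOSiMe3, which protects C2 from base-induced ring opening.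

Step 17
Reactants: 29 (2S)-2-[5-methoxy-2,4-bis(methoxymethoxy)phenyl]-5,7-bis(methoxymethoxy)-8-[(2R)-lavandulyl]chroman-4-one
Product: 30 (2S)-2-(2,4-dihydroxy-5-methoxyphenyl)-5,7-dihydroxy-8-[(2R)-lavandulyl]chroman-4-one
Conditions: HCl (1 M in MeOH), MeOH/THF, 0 °C → rt
Reagents that add atoms: none
Why: acid-catalysed acetal exchange of the four MOM ethers with methanol (the chelated 5-O-MOM should cleave fastest); dilute acid at low temperature is chosen to spare the lavandulyl alkenes and the C2 stereocentre.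

**Compound list**

1 | (S)-4-benzyloxazolidin-2-one | O=C1N[C@@H](Cc2ccccc2)CO1 | starting material
2 | 3-methylbut-2-enoyl chloride | CC(C)=CC(Cl)=O | starting material
3 | lithium (S)-4-benzyl-2-oxooxazolidin-3-ide | [Li+].O=C1[N-][C@@H](Cc2ccccc2)CO1 | intermediate (not isolated)
4 | (S)-4-benzyl-3-(3-methylbut-2-enoyl)oxazolidin-2-one | CC(C)=CC(=O)N1[C@@H](Cc2ccccc2)COC1=O | intermediate
5 | 1-bromo-3-methylbut-2-ene (prenyl bromide) | CC(C)=CCBr | starting material
6 | sodium (1Z)-1-[(4S)-4-benzyl-2-oxooxazolidin-3-yl]-3-methylbuta-1,3-dien-1-olate | [Na+].C=C(C)/C=C(\[O-])N1[C@@H](Cc2ccccc2)COC1=O | intermediate (not isolated)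
7 | (S)-4-benzyl-3-[(2S)-5-methyl-2-(prop-1-en-2-yl)hex-4-enoyl]oxazolidin-2-one | C=C(C)[C@H](CC=C(C)C)C(=O)N1[C@@H](Cc2ccccc2)COC1=O | intermediate
8 | (S)-lavandulol, (2S)-5-methyl-2-(prop-1-en-2-yl)hex-4-en-1-ol | C=C(C)[C@H](CC=C(C)C)CO | intermediate
9 | (S)-lavandulyl iodide, (3S)-3-(iodomethyl)-2,6-dimethylhepta-1,5-diene | C=C(C)[C@H](CC=C(C)C)CI | intermediate
10 | phloroglucinol (benzene-1,3,5-triol) | Oc1cc(O)cc(O)c1 | starting material
11 | 3,5-bis(methoxymethoxy)phenol | COCOc1cc(O)cc(OCOC)c1 | intermediate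
12 | 3,5-bis(methoxymethoxy)phenyl N,N-diethylcarbamate | CCN(CC)C(=O)Oc1cc(OCOC)cc(OCOC)c1 | intermediate
13 | [2-(diethylcarbamoyloxy)-4,6-bis(methoxymethoxy)phenyl]lithium | CCN(CC)C(=O)Oc1cc(OCOC)cc(OCOC)c1[Li] | intermediate (not isolated)
14 | 3,5-bis(methoxymethoxy)-2-(trimethylsilyl)phenyl N,N-diethylcarbamate | CCN(CC)C(=O)Oc1cc(OCOC)cc(OCOC)c1[Si](C)(C)C | intermediate
15 | [2-(diethylcarbamoyloxy)-4,6-bis(methoxymethoxy)-3-(trimethylsilyl)phenyl]lithium | CCN(CC)C(=O)Oc1c([Li])c(OCOC)cc(OCOC)c1[Si](C)(C)C | intermediate (not isolated)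
16 | 2-iodo-3,5-bis(methoxymethoxy)-6-(trimethylsilyl)phenyl N,N-diethylcarbamate | CCN(CC)C(=O)Oc1c(I)c(OCOC)cc(OCOC)c1[Si](C)(C)C | intermediate
17 | [(2S)-5-methyl-2-(prop-1-en-2-yl)hex-4-en-1-yl]zinc iodide | C=C(C)[C@H](CC=C(C)C)C[Zn]I | intermediate (not isolated)
18 | 3,5-bis(methoxymethoxy)-2-[(2R)-5-methyl-2-(prop-1-en-2-yl)hex-4-en-1-yl]-6-(trimethylsilyl)phenyl N,N-diethylcarbamate | C=C(C)[C@H](CC=C(C)C)Cc1c(OC(=O)N(CC)CC)c([Si](C)(C)C)c(OCOC)cc1OCOC | intermediate
19 | 3,5-bis(methoxymethoxy)-2-[(2R)-5-methyl-2-(prop-1-en-2-yl)hex-4-en-1-yl]-6-(trimethylsilyl)phenol | C=C(C)[C@H](CC=C(C)C)Cc1c(O)c([Si](C)(C)C)c(OCOC)cc1OCOC | intermediate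
20 | 3,5-bis(methoxymethoxy)-2-[(2R)-5-methyl-2-(prop-1-en-2-yl)hex-4-en-1-yl]-6-(trimethylsilyl)phenyl trifluoromethanesulfonate | C=C(C)[C@H](CC=C(C)C)Cc1c(OS(=O)(=O)C(F)(F)F)c([Si](C)(C)C)c(OCOC)cc1OCOC | intermediate
21 | 1-(2,4-dihydroxy-5-methoxyphenyl)ethan-1-one | CC(=O)c1cc(OC)c(O)cc1O | starting material
22 | 1-[5-methoxy-2,4-bis(methoxymethoxy)phenyl]ethan-1-one | CC(=O)c1cc(OC)c(OCOC)cc1OCOC | intermediate
23 | methyl 3-[5-methoxy-2,4-bis(methoxymethoxy)phenyl]-3-oxopropanoate | COC(=O)CC(=O)c1cc(OC)c(OCOC)cc1OCOC | intermediate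
24 | methyl (3S)-3-hydroxy-3-[5-methoxy-2,4-bis(methoxymethoxy)phenyl]propanoate | COC(=O)C[C@H](O)c1cc(OC)c(OCOC)cc1OCOC | intermediate
25 | methyl (3S)-3-[5-methoxy-2,4-bis(methoxymethoxy)phenyl]-3-(trimethylsilyloxy)propanoate | COC(=O)C[C@H](O[Si](C)(C)C)c1cc(OC)c(OCOC)cc1OCOC | intermediate
26 | cesium (1S)-3-methoxy-1-[5-methoxy-2,4-bis(methoxymethoxy)phenyl]-3-oxopropan-1-olate | [Cs+].COC(=O)C[C@H]([O-])c1cc(OC)c(OCOC)cc1OCOC | intermediate (not isolated)
27 | 4,6-bis(methoxymethoxy)-3-[(2R)-5-methyl-2-(prop-1-en-2-yl)hex-4-en-1-yl]-1,2-didehydrobenzene | C=C(C)[C@H](CC=C(C)C)CC1=C(OCOC)C=C(OCOC)C#C1 | intermediate (not isolated)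
28 | cesium salt of the C4a aryl anion of methyl (3S)-3-{3,5-bis(methoxymethoxy)-2-[(2R)-lavandulyl]phenoxy}-3-[5-methoxy-2,4-bis(methoxymethoxy)phenyl]propanoate (anion ortho to the ether oxygen) | [Cs+].C=C(C)[C@H](CC=C(C)C)Cc1c(OCOC)cc(OCOC)[c-]c1O[C@H](c1cc(OC)c(OCOC)cc1OCOC)CC(=O)OC | intermediate (not isolated)
29 | (2S)-2-[5-methoxy-2,4-bis(methoxymethoxy)phenyl]-5,7-bis(methoxymethoxy)-8-[(2R)-5-methyl-2-(prop-1-en-2-yl)hex-4-en-1-yl]-2,3-dihydro-4H-chromen-4-one | C=C(C)[C@H](CC=C(C)C)Cc1c(OCOC)cc(OCOC)c2c1O[C@H](c1cc(OC)c(OCOC)cc1OCOC)CC2=O | intermediate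
30 | (2S)-2-(2,4-dihydroxy-5-methoxyphenyl)-5,7-dihydroxy-8-[(2R)-5-methyl-2-(prop-1-en-2-yl)hex-4-en-1-yl]-2,3-dihydro-4H-chromen-4-one | C=C(C)[C@H](CC=C(C)C)Cc1c(O)cc(O)c2c1O[C@H](c1cc(OC)c(O)cc1O)CC2=O | target

**Summary**

Total step count: 17.
Longest linear sequence: 9 steps (steps 1–4, 9–11, 16, 17; equally steps 5–11, 16, 17).

Steps most likely to fail:

1. Step 16 (proposed new method). The naked alkoxide may fragment by retro-aldol reaction before it meets the aryne, the alkoxide may attack C4a under steric pressure from the C8 side chain, the aryl anion may be protonated before it acylates, or C2 may epimerise through base-induced ring opening and reclosure. The fallback uses known chemistry, sets out from 24 and 20 and comes back at 29. Compound 24 is dehydrated (MsCl, Et3N, CH2Cl2; then DBU) to methyl (E)-3-[5-methoxy-2,4-bis(methoxymethoxy)phenyl]prop-2-enoate F1, which is saponified (LiOH, THF/H2O) to (E)-3-[5-methoxy-2,4-bis(methoxymethoxy)phenyl]prop-2-enoic acid F2. F2 and 20 (CsF, THF, 125 °C, sealed tube) undergo the known C–O insertion of an aryne into a carboxylic acid (carboxylate adds at C8a, the acyl group shifts to C4a) to give the 2'-hydroxychalcone F3 as its phenoxide. F3 closes in the same flask by oxa-Michael addition, the known route from arynes and alpha,beta-unsaturated acids to chroman-4-ones, to give 29 together with its (2R) epimer F4. The two diastereomers are separated by preparative HPLC, and F4 is returned to the equilibrium with F3 by mild base. C2 is then controlled by separation instead of by chirality transfer.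

2. Step 9. The homoallylic chain may scramble through radical 3-exo cyclisation and ring opening during zinc insertion, or 16 may be protodeiodinated because transmetalation to the doubly ortho-substituted arylpalladium is slow. The fallback sets out from 9 and 16 and comes back at 18. Compound 9 undergoes iodine–lithium exchange (t-BuLi, Et2O, −78 °C) and the alkyllithium is captured with B-methoxy-9-BBN to give lithium 9-methoxy-9-[(2S)-lavandulyl]-9-boranuidabicyclo[3.3.1]nonane F5. F5 is then coupled with 16 in a B-alkyl Suzuki–Miyaura reaction (PdCl2(dppf), aq. K3PO4, DMF/THF, rt → 50 °C). This replaces the radical-type metal insertion by a polar exchange and the zinc nucleophile by a borinate.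

3. Step 17. The freed 7-hydroxyl may add under acid catalysis to the isopropenyl or prenyl double bond (chroman formation), and acid-promoted ionisation of the C2–O1 bond, assisted by the electron-rich ring B, may erode the C2 configuration. The fallback sets out from 29 and comes back at 30. Compound 29 is treated with TMSOTf and 2,2'-bipyridyl (CH2Cl2, 0 °C → rt), a non-protic activation that converts aryl MOM ethers into aryl silyl ethers, to give the tetrakis(trimethylsilyl) ether F6. F6 is hydrolysed under neutral conditions (H2O/MeOH, rt) to 30.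

Further compounds
F1 | step 16 | methyl (E)-3-[5-methoxy-2,4-bis(methoxymethoxy)phenyl]prop-2-enoate | COC(=O)/C=C/c1cc(OC)c(OCOC)cc1OCOC
F2 | step 16 | (E)-3-[5-methoxy-2,4-bis(methoxymethoxy)phenyl]prop-2-enoic acid | OC(=O)/C=C/c1cc(OC)c(OCOC)cc1OCOC
F3 | step 16 | (E)-1-{2-hydroxy-4,6-bis(methoxymethoxy)-3-[(2R)-5-methyl-2-(prop-1-en-2-yl)hex-4-en-1-yl]phenyl}-3-[5-methoxy-2,4-bis(methoxymethoxy)phenyl]prop-2-en-1-one | C=C(C)[C@H](CC=C(C)C)Cc1c(O)c(C(=O)/C=C/c2cc(OC)c(OCOC)cc2OCOC)c(OCOC)cc1OCOC
F4 | step 16 | (2R)-2-[5-methoxy-2,4-bis(methoxymethoxy)phenyl]-5,7-bis(methoxymethoxy)-8-[(2R)-5-methyl-2-(prop-1-en-2-yl)hex-4-en-1-yl]-2,3-dihydro-4H-chromen-4-one | C=C(C)[C@H](CC=C(C)C)Cc1c(OCOC)cc(OCOC)c2c1O[C@@H](c1cc(OC)c(OCOC)cc1OCOC)CC2=O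
F5 | step 9 | lithium 9-methoxy-9-[(2S)-5-methyl-2-(prop-1-en-2-yl)hex-4-en-1-yl]-9-boranuidabicyclo[3.3.1]nonane | [Li+].C=C(C)[C@H](CC=C(C)C)C[B-]1(OC)C2CCCC1CCC2
F6 | step 17 | (2S)-2-[5-methoxy-2,4-bis(trimethylsilyloxy)phenyl]-5,7-bis(trimethylsilyloxy)-8-[(2R)-5-methyl-2-(prop-1-en-2-yl)hex-4-en-1-yl]-2,3-dihydro-4H-chromen-4-one | C=C(C)[C@H](CC=C(C)C)Cc1c(O[Si](C)(C)C)cc(O[Si](C)(C)C)c2c1O[C@H](c1cc(OC)c(O[Si](C)(C)C)cc1O[Si](C)(C)C)CC2=O
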